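**Plan**
1. Retrosynthetic cuts, in order: the silyl ether on the ring B phenol; O1–C2 and C4–C4a of the pyran ring, which releases 3-methylbut-2-enal; C6–C7 and C4a–C5 of ring A; then the C8–CH2 prenyl bond and the carbonyl–alkyne bond of the ynone.
2. Enabling feature: ring A (C4a, C5, C6, C7, C8, C8a) has oxygen on C7 and C8a in a 1,3-relationship, the prenyl group on C8 between them, the ketone on C6 beside C7–OH, and only hydrogen on C5. C7–C8–C8a–C4a is therefore the chain of a 2-prenylacetoacetate, used as its bis-silyl dienol ether, and C5–C6 is the triple bond of a terminal ynone.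
3. Forward order: a diene arm (three steps) and an ynone arm (three steps) meet in a [4+2] cycloaddition/aromatisation that builds ring A. The pyran ring then closes at C4a by condensation and oxa-6π closure, and fluoride frees the ring B phenol.
4. Stereochemistry: the target has no stereocentre and no open-chain double bond with E/Z isomers, and C3=C4 is cis by ring constraint. Only regiochemistry has to be controlled.

Key step: step 7

Remark: 4, 5 and 6 are used as E/Z mixtures because every trigonal carbon concerned ends up in the aromatic ring. 3, 11 and 13 are racemic and their stereocentres are lost again.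

Step 1
Reactants: 1 methyl acetoacetate; 2 prenyl bromide (1-bromo-3-methylbut-2-ene)
Product: 3 methyl 2-acetyl-5-methylhex-4-enoate (racemic)
Conditions: K2CO3, acetone, reflux (slight excess of 1)
Reagents that add atoms: none
Why: In this acetoacetic ester alkylation (SN2) the soft stabilised enolate attacks the primary carbon of the allylic bromide through carbon rather than oxygen, a slight excess of 1 holds back double alkylation, and the new stereocentre is racemic and is erased in step 2.

Step 2
Reactants: 3 methyl 2-acetyl-5-methylhex-4-enoate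
Product: 4 methyl 5-methyl-2-[1-(trimethylsilyloxy)ethylidene]hex-4-enoate (E/Z mixture)
Conditions: TMSCl, Et3N, toluene, rt, 2–3 d; filtration under argon
Reagents that add atoms: chlorotrimethylsilane, C[Si](C)(C)Cl
Why: Soft enolisation and O-silylation of a β-keto ester with an amine base and a chlorosilane should give the conjugated β-silyloxy enoate, and the ester and the prenyl olefin are inert to these reagents.

Step 3
Reactants: 4 methyl 5-methyl-2-[1-(trimethylsilyloxy)ethylidene]hex-4-enoate
Product: 6 1-methoxy-2-(3-methylbut-2-enyl)-1,3-bis(trimethylsilyloxy)buta-1,3-diene, via lithium dienolate 5 (not isolated)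
Conditions: LiN(iPr)2 (commercial solution), THF, −78 °C; TMSCl, −78 °C to rt; hexane, filtration under argon, used crude
Reagents that add atoms: chlorotrimethylsilane, C[Si](C)(C)Cl
Why: Kinetic γ-deprotonation of the β-silyloxy enoate at its methyl group gives the extended ester dienolate 5, which the hard chlorosilane traps on oxygen (silyl ketene acetal formation), and this is the standard second stage in making 1-alkoxy-1,3-bis(silyloxy)dienes.

Step 4
Reactants: 7 3-(4-hydroxyphenyl)propanoic acid
Product: 8 3-(4-hydroxyphenyl)-N-methoxy-N-methylpropanamide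
Conditions: MeNH(OMe)·HCl, EDC·HCl, Et3N, CH2Cl2–DMF, 0 °C to rt
Reagents that add atoms: N,O-dimethylhydroxylamine hydrochloride, CNOC.Cl
Why: In this carbodiimide amide coupling the liberated amine outcompetes the phenol for the activated acid, so the phenol needs no protection yet.

Step 5
Reactants: 8 3-(4-hydroxyphenyl)-N-methoxy-N-methylpropanamide
Product: 9 N-methoxy-N-methyl-3-[4-(triisopropylsilyloxy)phenyl]propanamide
Conditions: TIPSCl, imidazole, DMF, rt
Reagents that add atoms: chlorotriisopropylsilane, CC(C)[Si](Cl)(C(C)C)C(C)C
Why: Imidazole-promoted silylation of the phenol installs a bulky silyl ether that should withstand the Grignard reagent, the dilute acid of step 7 and the hot amine acetate of step 8, yet is removed by fluoride.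

Step 6
Reactants: 9 N-methoxy-N-methyl-3-[4-(triisopropylsilyloxy)phenyl]propanamide; 10 ethynylmagnesium bromide
Product: 12 5-[4-(triisopropylsilyloxy)phenyl]pent-1-yn-3-one, via magnesium-chelated tetrahedral adduct 11 (not isolated)
Conditions: THF, −20 to 0 °C; poured into cold 1 M aq HCl/Et2O, rapid extraction
Reagents that add atoms: none
Why: In this Weinreb ketone synthesis chelate 11 persists until the quench, so no second addition occurs, and the inverse quench into cold acid protonates the released N,O-dimethylhydroxylamine before it can add to the terminal ynone.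

Step 7
Reactants: 6 1-methoxy-2-(3-methylbut-2-enyl)-1,3-bis(trimethylsilyloxy)buta-1,3-diene; 12 5-[4-(triisopropylsilyloxy)phenyl]pent-1-yn-3-one
Product: 15 1-[2,4-dihydroxy-3-(3-methylbut-2-enyl)phenyl]-3-[4-(triisopropylsilyloxy)phenyl]propan-1-one, via cyclohexa-1,4-diene adduct 13 (not isolated), via bis(trimethylsilyl) aryl ether 14 (not isolated)
Conditions: 6 (1.5 equiv), toluene, 0 °C to rt, then 60 °C; 1 M aq HCl, THF, 0 °C
Reagents that add atoms: none
Why: The CH2 terminus of 6, to which both the 3-silyloxy group and the ketene acetal push electron density, bonds to the unsubstituted β-carbon of ynone 12 (C4a–C5) while the ketene acetal carbon bonds to the α-carbon (C6–C7), either in one strongly asynchronous [4+2] event or as a Mukaiyama–Michael addition whose allenolate closes on the silyloxycarbenium carbon. Adduct 13 holds a doubly allylic CH2 that is γ to the ketone and 1,4 to the ketal methoxy group, so it should lose methanol on warming to give arene 14, and cold dilute acid then cleaves the two labile aryl trimethylsilyl ethers while the hindered triisopropylsilyl ether and the prenyl olefin stay intact. The closest known reaction type is the Diels–Alder/aromatisation of 1-alkoxy-1,3-bis(silyloxy)buta-1,3-dienes, 2-alkyl members included, with acetylenic esters and ketones to give resorcinol derivatives. Ring A closes as a six-membered carbocycle in the intermolecular [4+2] mode, four carbons from the diene (C7, C8, C8a, C4a) and two from the alkyne (C5, C6). The only stereocentre formed, the ketal carbon of 13, arises racemic and vanishes on aromatisation, so no stereocontrol is called for. The step needs regioselectivity, which the polarity match between the nucleophilic CH2 terminus and the electrophilic alkyne CH secures and which places the acyl-bearing carbon next to the future C7–OH, and it needs the [4+2] mode to win over a 1,3-dinucleophile [3+3] mode, which the prenyl group on C2 of the diene blocks because that path could not aromatise, while the absence of any Lewis acid avoids 1,2-addition to the ketone.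

Step 8
Reactants: 15 1-[2,4-dihydroxy-3-(3-methylbut-2-enyl)phenyl]-3-[4-(triisopropylsilyloxy)phenyl]propan-1-one; 16 3-methylbut-2-enal
Product: 18 1-[7-hydroxy-2,2-dimethyl-8-(3-methylbut-2-enyl)-2H-chromen-6-yl]-3-[4-(triisopropylsilyloxy)phenyl]propan-1-one, via ortho-quinone methide 17 (not isolated)
Conditions: ethylenediammonium diacetate (20 mol %), xylene, reflux
Reagents that add atoms: none
Why: Amine-salt-catalysed Knoevenagel-type condensation of the enal, as its iminium ion, at the only unsubstituted carbon next to a hydroxyl gives ortho-quinone methide 17, whose oxa-6π electrocyclisation closes the pyran ring (a formal [3+3] chromene annulation known for acylresorcinols), while the other hydroxyl stays locked in a hydrogen bond to the ketone.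

Step 9
Reactants: 18 1-[7-hydroxy-2,2-dimethyl-8-(3-methylbut-2-enyl)-2H-chromen-6-yl]-3-[4-(triisopropylsilyloxy)phenyl]propan-1-one
Product: 19 1-[7-hydroxy-2,2-dimethyl-8-(3-methylbut-2-enyl)-2H-chromen-6-yl]-3-(4-hydroxyphenyl)propan-1-one
Conditions: Bu4NF, AcOH, THF, 0 °C
Reagents that add atoms: none
Why: Fluoride-driven cleavage of the aryl silyl ether, buffered with acetic acid, should free the phenol without any strong acid that could cyclise the prenyl group onto the neighbouring hydroxyl or open the chromene.

**Compound list**
1 | methyl acetoacetate | COC(=O)CC(C)=O | starting material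
2 | 1-bromo-3-methylbut-2-ene (prenyl bromide) | CC(C)=CCBr | starting material
3 | methyl 2-acetyl-5-methylhex-4-enoate (racemic) | COC(=O)C(CC=C(C)C)C(C)=O | intermediate
4 | methyl 5-methyl-2-[1-(trimethylsilyloxy)ethylidene]hex-4-enoate (E/Z mixture) | COC(=O)C(CC=C(C)C)=C(C)O[Si](C)(C)C | intermediate
5 | lithium dienolate of 4, lithium 1-methoxy-2-(3-methylbut-2-enyl)-3-(trimethylsilyloxy)buta-1,3-dien-1-olate (not isolated) | COC(O[Li])=C(CC=C(C)C)C(=C)O[Si](C)(C)C | intermediate
6 | 1-methoxy-2-(3-methylbut-2-enyl)-1,3-bis(trimethylsilyloxy)buta-1,3-diene (ketene acetal geometry as formed) | COC(O[Si](C)(C)C)=C(CC=C(C)C)C(=C)O[Si](C)(C)C | intermediate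
7 | 3-(4-hydroxyphenyl)propanoic acid | O=C(O)CCc1ccc(O)cc1 | starting material
8 | 3-(4-hydroxyphenyl)-N-methoxy-N-methylpropanamide | CON(C)C(=O)CCc1ccc(O)cc1 | intermediate
9 | N-methoxy-N-methyl-3-[4-(triisopropylsilyloxy)phenyl]propanamide | CON(C)C(=O)CCc1ccc(O[Si](C(C)C)(C(C)C)C(C)C)cc1 | intermediate
10 | ethynylmagnesium bromide | C#C[Mg]Br | starting material
11 | bromomagnesium alkoxide of 3-[methoxy(methyl)amino]-5-[4-(triisopropylsilyloxy)phenyl]pent-1-yn-3-ol (chelated tetrahedral adduct, racemic, not isolated) | C#CC(O[Mg]Br)(CCc1ccc(O[Si](C(C)C)(C(C)C)C(C)C)cc1)N(C)OC | intermediate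
12 | 5-[4-(triisopropylsilyloxy)phenyl]pent-1-yn-3-one | C#CC(=O)CCc1ccc(O[Si](C(C)C)(C(C)C)C(C)C)cc1 | intermediate
13 | 1-[6-methoxy-5-(3-methylbut-2-enyl)-4,6-bis(trimethylsilyloxy)cyclohexa-1,4-dien-1-yl]-3-[4-(triisopropylsilyloxy)phenyl]propan-1-one (racemic, not isolated) | COC1(O[Si](C)(C)C)C(CC=C(C)C)=C(O[Si](C)(C)C)CC=C1C(=O)CCc1ccc(O[Si](C(C)C)(C(C)C)C(C)C)cc1 | intermediate
14 | 1-[3-(3-methylbut-2-enyl)-2,4-bis(trimethylsilyloxy)phenyl]-3-[4-(triisopropylsilyloxy)phenyl]propan-1-one (not isolated) | CC(C)=CCc1c(O[Si](C)(C)C)ccc(C(=O)CCc2ccc(O[Si](C(C)C)(C(C)C)C(C)C)cc2)c1O[Si](C)(C)C | intermediate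
15 | 1-[2,4-dihydroxy-3-(3-methylbut-2-enyl)phenyl]-3-[4-(triisopropylsilyloxy)phenyl]propan-1-one | CC(C)=CCc1c(O)ccc(C(=O)CCc2ccc(O[Si](C(C)C)(C(C)C)C(C)C)cc2)c1O | intermediate
16 | 3-methylbut-2-enal | CC(C)=CC=O | starting material
17 | 3-hydroxy-2-(3-methylbut-2-enyl)-6-(3-methylbut-2-enylidene)-4-{3-[4-(triisopropylsilyloxy)phenyl]propanoyl}cyclohexa-2,4-dien-1-one (exocyclic geometry not fixed, the carbonyl-syn form closes, not isolated) | CC(C)=CC=C1C=C(C(=O)CCc2ccc(O[Si](C(C)C)(C(C)C)C(C)C)cc2)C(O)=C(CC=C(C)C)C1=O | intermediate
18 | 1-[7-hydroxy-2,2-dimethyl-8-(3-methylbut-2-enyl)-2H-chromen-6-yl]-3-[4-(triisopropylsilyloxy)phenyl]propan-1-one | CC(C)=CCc1c(O)c(C(=O)CCc2ccc(O[Si](C(C)C)(C(C)C)C(C)C)cc2)cc2c1OC(C)(C)C=C2 | intermediate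
19 | 1-[7-hydroxy-2,2-dimethyl-8-(3-methylbut-2-enyl)-2H-chromen-6-yl]-3-(4-hydroxyphenyl)propan-1-one | CC(C)=CCc1c(O)c(C(=O)CCc2ccc(O)cc2)cc2c1OC(C)(C)C=C2 | target

**Total step count:** 9.
**Longest linear sequence:** 6 steps (1 → 3 → 4 → 6 → 15 → 18 → 19, and equally 7 → 8 → 9 → 12 → 15 → 18 → 19).

**Steps most likely to fail**

Step 7.
- What may go wrong:
  - The addition may stop after the first C–C bond, giving conjugate addition without ring closure.
  - The terminal ynone may oligomerise faster than it is trapped.
  - The diene may be protodesilylated by moisture or by the released methanol.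
  - Aromatisation may proceed by loss of silanol in place of methanol, leaving the C7 oxygen methylated.
- Fallback: ring A is bought rather than built and is dressed by directed ortho-metalation. The sequence sets out from amide 9, together with bromide 2 and commercial resorcinol, and comes back to the route at 15. Resorcinol is converted with MOMCl and iPr2NEt in CH2Cl2 into 1,3-bis(methoxymethoxy)benzene F1. Lithiation between the two acetal oxygens (n-BuLi, THF, 0 °C) and alkylation with 2 should give 1,3-bis(methoxymethoxy)-2-(3-methylbut-2-enyl)benzene F2. A second directed lithiation next to one acetal (n-BuLi, TMEDA, THF, 0 °C) and acylation with 9 should give 1-[2,4-bis(methoxymethoxy)-3-(3-methylbut-2-enyl)phenyl]-3-[4-(triisopropylsilyloxy)phenyl]propan-1-one F3. Mild acid methanolysis (catalytic HCl, MeOH, 40 °C) then returns 15.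

Step 8.
- What may go wrong: C–C bond formation at the one open ring position may be slow. The hydrogen bond between the ortho hydroxyl and the ketone localises the ring π bonds so that the enol-type reactivity of the free hydroxyl points toward the blocked, prenyl-bearing carbon. Self-condensation of the enal can then consume the reagent.
- Fallback: the pyran carbons are first attached to oxygen and then delivered to carbon by a sigmatropic shift. The sequence sets out from 15 and comes back at 18. Selective O-alkylation of the non-chelated 4-hydroxyl with 3-chloro-3-methylbut-1-yne (K2CO3, KI, acetone, reflux) should give 1-[2-hydroxy-4-(2-methylbut-3-yn-2-yloxy)-3-(3-methylbut-2-enyl)phenyl]-3-[4-(triisopropylsilyloxy)phenyl]propan-1-one F4. Heating in o-xylene at 140 °C should bring about aromatic Claisen rearrangement to the free ortho carbon, a 1,5-hydrogen shift and oxa-6π closure to 18.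

Step 6.
- What may go wrong: the liberated N,O-dimethylhydroxylamine may add in conjugate fashion to the terminal ynone during the quench, and the ynone may oligomerise under basic conditions.
- Fallback: the ketone is reached by oxidation, so that no amine is ever present beside the ynone. The sequence sets out from 9 and comes back at 12. Reduction with iBu2AlH (THF, −78 °C) should give 3-[4-(triisopropylsilyloxy)phenyl]propanal F5. Addition of 10 (THF, 0 °C) should give racemic 5-[4-(triisopropylsilyloxy)phenyl]pent-1-yn-3-ol F6. Oxidation with MnO2 in CH2Cl2 at rt returns 12.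

**Further compounds**
F1 | step 7 | 1,3-bis(methoxymethoxy)benzene | COCOc1cccc(OCOC)c1
F2 | step 7 | 1,3-bis(methoxymethoxy)-2-(3-methylbut-2-enyl)benzene | COCOc1cccc(OCOC)c1CC=C(C)C
F3 | step 7 | 1-[2,4-bis(methoxymethoxy)-3-(3-methylbut-2-enyl)phenyl]-3-[4-(triisopropylsilyloxy)phenyl]propan-1-one | COCOc1ccc(C(=O)CCc2ccc(O[Si](C(C)C)(C(C)C)C(C)C)cc2)c(OCOC)c1CC=C(C)C
F4 | step 8 | 1-[2-hydroxy-4-(2-methylbut-3-yn-2-yloxy)-3-(3-methylbut-2-enyl)phenyl]-3-[4-(triisopropylsilyloxy)phenyl]propan-1-one | C#CC(C)(C)Oc1ccc(C(=O)CCc2ccc(O[Si](C(C)C)(C(C)C)C(C)C)cc2)c(O)c1CC=C(C)C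
F5 | step 6 | 3-[4-(triisopropylsilyloxy)phenyl]propanal | O=CCCc1ccc(O[Si](C(C)C)(C(C)C)C(C)C)cc1
F6 | step 6 | 5-[4-(triisopropylsilyloxy)phenyl]pent-1-yn-3-ol (racemic) | C#CC(O)CCc1ccc(O[Si](C(C)C)(C(C)C)C(C)C)cc1
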